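Leftover substrate was my starting point: in the noon run at 6.00 d hardly any remained, 1.0 % of the charge, while product stood at 31.9 %, so 67.1 % of the charge was neither. With the coupling partner at 1.3 equiv, substrate is the limiting reagent of the noon run, so its balance holds substrate, product and this unseen share, and the question for a cold flask is how fast product is fed from that share.

| setting | noon | winter | autumn | amber | red | grey | ochre |
|---|---|---|---|---|---|---|---|
| substrate | 0.12 M | 0.19 M | 0.25 M | 0.25 M | 0.25 M | 0.25 M | 0.25 M |
| coupling partner | 1.3 equiv | 1.3 equiv | 0.65 equiv | 1.30 equiv | 1.30 equiv | 1.30 equiv | 1.30 equiv |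
| temperature | 36 °C | 61 °C | 36 °C | 70 °C | 25 °C | 40 °C | 55 °C |
| remark | run made earlier | run made earlier | run made earlier |  |  |  |  |
| time |  |  |  | 10 d | 10 d | 10 d | 10 d |

- noon (time / d: product / %, substrate / %): 6.00: 31.9, 1.0; 15.0: 56.1, 0.5; 25.0: 61.4, 0; 30.0: 64.1, 0.4; 40.0: 65.3, 0
- winter (time / d: product / %, substrate / %): 1.04: 38.6, 0; 1.67: 43.0, 0.2; 2.50: 45.2, 0.4; 4.00: 46.8, 0; 5.00: 46.6, 0; 8.00: 47.0, 0.1; 12.0: 46.5, 0.2
- autumn (time / d: product / %, substrate / %): 3.00: 9.9, 9.1; 6.00: 27.1, 1.1; 15.0: 45.7, 0; 20.0: 49.3, 0; 40.0: 52.5, 0

(standard deviation of a reading: 0.5 percentage points)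

1. the best flask by amount of product, in percent of the substrate charged; "all alike" if 1.5 percentage points covers them all (amber / red / grey / ochre / all alike)
2. amount of product at the end, in percent of the substrate charged, amber
3. amount of product at the end, in percent of the substrate charged, red
4. amount of product at the end, in percent of the substrate charged, grey
5. amount of product at the end, in percent of the substrate charged, ochre

- the earlier runs were read with a standard deviation of 0.5 percentage points

I read the shortfall of product below its plateau. It shrank at 0.143 /d in the noon run and at 1.18 /d in the winter run. Carried to 25 °C by the same factor per degree, these readings gave red 0.0567 /d, its clearing rate, the fraction of the shortfall removed per day.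

I then solved two versions of red. With substrate gone at once, red reaches 0.433 of its plateau by 10 d. With substrate leaving no faster than the clearing rate, two equal steps in line, red reaches 0.111. I put red between them, because in the autumn run at 36 °C substrate fell at 0.704 /d, faster than the noon clearing rate, yet not at once. I took grey as best: I reckoned it to clear at 0.201 /d, faster than red, and the winter run, hotter but also charged at a different concentration, read lower at its plateau than the noon run.

The forecast named grey best, with amber 43 %, red 38 %, grey 68 % and ochre 59 %, and said “Kinetics matter in the cold.”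

The flasks gave grey as best: amber 41.8 %, red 13.2 %, grey 65.4 %, ochre 55.3 %.

    coupling partner + intermediate B → intermediate D (k = 0.0760 /M/h, Ea = 62.0 kJ/mol)
    intermediate C → intermediate D (k = 0.110 /h, Ea = 109 kJ/mol)
    intermediate D ⇌ product (K = 5.70, k = 0.0410 /h, Ea = 115 kJ/mol, ΔH = −27.0 kJ/mol)
    substrate → intermediate B (k = 0.0270 /h, Ea = 95.0 kJ/mol)
    intermediate A → decomposed reagent (k = 0.0140 /h, Ea = 114 kJ/mol)
    substrate → intermediate A (k = 0.0280 /h, Ea = 111 kJ/mol)
    coupling partner + intermediate A → intermediate C (k = 0.100 /M/h, Ea = 78.0 kJ/mol)
    (constants at 40 °C)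

At 100 d red reached 80.4 %, so at 10 d it stood at 0.164 of that value, between 0.111 and 0.433. Red read at 2.5 d is the neighbouring flask. The same 0.0567 /d gives 0.132 and 0.00915 there for the two versions, but its product, 0.426 %, was 0.00529 of the value at 100 d, below the lower version. Substrate stood at 63.4 %, so 36.2 % of the charge was neither: intermediate A 12.1 %, intermediate B 16.6 %, intermediate C 2.29 %, intermediate D 4.49 % and decomposed reagent 0.665 %.

The runs come from a simulation for an exercise; scatter was added.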